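**Plan**
Retrosynthesis: the 1,6-oxirane is cut at C6–O (C1 tertiary oxygen plus a C6 leaving group). C4=C5 with C6–OH is traced back to a 5,6-oxirane, the C3 benzoate C–O bond to a 2,3-oxirane, and the C2–O and C3–O bonds of that oxirane are cut last; the three esters are cut at acyl–O.
Forward: benzoic acid supplies the carbocycle and C7. Birch reduction, C1 hydroxylation, silylation and reduction give achiral dienol 9, in which C1, its oxygen and C7 lie on the mirror plane of a cyclohexa-2,5-diene whose two alkenes become C2–C3 and C5–C6.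
Ring order: the 2,3-oxirane is closed in step 6 and opened at C3, a 5,6-oxirane is closed in step 8 and opened at C5, and the 1,6-oxirane of the target is closed last (step 14).
Stereochemistry: a chiral vanadium–bishydroxamate catalyst picks one enantiotopic alkene while C7–OH fixes the face (C1, C2). C3 comes from anti opening by benzoate. C6 comes from a second C7–OH-directed epoxidation, then inversion in the final closure.

Key step: step 6

Remark: locants C1–C7 and descriptors follow the target numbering (C1 = oxirane carbon carrying C7H2O, C2 = CHOAc, C3 = CHOBz); β is the ring face of C7 and α the face of the C1 oxygen.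
Assumption: the sense of induction of the bishydroxamic acid ligand on dienol 9 cannot be predicted with certainty. The ligand from (1R,2R)-cyclohexane-1,2-diamine (N,N'-dihydroxy-N,N'-bis(2,2-diphenylacetyl), or a bulkier N-acyl analogue) is written; its mirror image is used if a test run gives the antipode of 11.

**Route**

Step 1
Reactants: 1 benzoic acid
Product: 2 cyclohexa-2,5-diene-1-carboxylic acid
Conditions: Na, NH3(l), EtOH, −78 °C; NH4Cl; aq. HCl
Reagents that add atoms: none
Why: Birch reduction of a benzoate; the carboxylate stabilises charge at the ipso carbon, so protons arrive at C1 and C4 and the unconjugated 2,5-diene results.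

Step 2
Reactants: 2 cyclohexa-2,5-diene-1-carboxylic acid; 3 (trimethylsilyl)diazomethane
Product: 4 methyl cyclohexa-2,5-diene-1-carboxylate
Conditions: Me3SiCHN2, toluene/MeOH, 0 °C → rt
Reagents that add atoms: (trimethylsilyl)diazomethane, C[Si](C)(C)C=[N+]=[N-]
Why: Diazoalkane esterification (O-methylation of the carboxylate by a methyldiazonium species) runs under neutral conditions, so the skipped diene should not drift into conjugation.

Step 3
Reactants: 4 methyl cyclohexa-2,5-diene-1-carboxylate; 5 2-(phenylsulfonyl)-3-phenyloxaziridine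
Product: 6 methyl 1-hydroxycyclohexa-2,5-diene-1-carboxylate
Conditions: KN(SiMe3)2, THF, −78 °C; then 5, −78 °C; aq. NH4Cl
Reagents that add atoms: 2-(phenylsulfonyl)-3-phenyloxaziridine, O=S(=O)(N1OC1c1ccccc1)c1ccccc1
Why: Davis oxidation (electrophilic α-hydroxylation of an ester enolate by an N-sulfonyloxaziridine); the cross-conjugated dienolate reacts at C1, the site of Birch-type alkylations, and the cold buffered quench protects the dehydration-prone bis-allylic carbinol.

Step 4
Reactants: 6 methyl 1-hydroxycyclohexa-2,5-diene-1-carboxylate; 7 tert-butyldimethylsilyl trifluoromethanesulfonate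
Product: 8 methyl 1-(tert-butyldimethylsilyloxy)cyclohexa-2,5-diene-1-carboxylate
Conditions: tBuMe2SiOTf, 2,6-lutidine, CH2Cl2, 0 °C → rt
Reagents that add atoms: tert-butyldimethylsilyl trifluoromethanesulfonate, CC(C)(C)[Si](C)(C)OS(=O)(=O)C(F)(F)F
Why: Silylation of a tertiary alcohol with a silyl triflate and a hindered pyridine base; the ether blocks loss of water to methyl benzoate and masks the C1 oxygen so that it cannot act as a directing group later.

Step 5
Reactants: 8 methyl 1-(tert-butyldimethylsilyloxy)cyclohexa-2,5-diene-1-carboxylate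
Product: 9 [1-(tert-butyldimethylsilyloxy)cyclohexa-2,5-dien-1-yl]methanol
Conditions: iBu2AlH, CH2Cl2, −78 → 0 °C; aq. potassium sodium tartrate
Reagents that add atoms: none
Why: Hydride reduction of an ester to the primary alcohol; the cold aluminium alkoxide should not trigger silyl migration from the tertiary to the primary oxygen, and the isolated alkenes are inert.

Step 6
Reactants: 9 [1-(tert-butyldimethylsilyloxy)cyclohexa-2,5-dien-1-yl]methanol; 10 cumene hydroperoxide
Product: 11 [(1R,2S,3S)-1-(tert-butyldimethylsilyloxy)-2,3-epoxycyclohex-5-en-1-yl]methanol (oxirane β, cis to CH2OH)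
Conditions: VO(OiPr)3 (2 mol%), (R,R)-bishydroxamic acid ligand (4 mol%), cumene hydroperoxide (1.1 equiv), toluene, 0 °C → rt
Reagents that add atoms: cumene hydroperoxide, CC(C)(OO)c1ccccc1
Why: The pentavalent vanadium centre, held in the C2-symmetric bishydroxamate pocket, exchanges an isopropoxide for the C7 hydroxyl and binds the hydroperoxide, so the activated peroxide oxygen is passed within the complex to a ring alkene, as in the known vanadium–bishydroxamic acid epoxidation of homoallylic alcohols. The oxirane closes by concerted suprafacial [2+1] oxygen-atom transfer that forms the C2–O and C3–O bonds together. C2 and C3 are set on the β face because the oxidant is tethered through C7–O–vanadium and cannot reach the α face. C1 becomes a stereocentre through the ligand's choice between the enantiotopic C2=C3 and C5=C6 alkenes, the two chelated transition states differing in how the ring sits against the N-acyl groups. The step needs enantiotopic-group selectivity and mono-epoxidation: the silyl ether removes the competing allylic direction by the C1 oxygen, and because the minor enantiomer keeps the alkene the catalyst prefers, it should be drained to the separable meso bis-epoxide faster than 11, so stopping short of full conversion should raise the enantiomeric purity.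

Step 7
Reactants: 11 [(1R,2S,3S)-1-(tert-butyldimethylsilyloxy)-2,3-epoxycyclohex-5-en-1-yl]methanol; 1 benzoic acid
Product: 12 (1R,2S,3R)-1-(tert-butyldimethylsilyloxy)-2-hydroxy-1-(hydroxymethyl)cyclohex-5-en-3-yl benzoate (2β-OH, 3α-OBz)
Conditions: PhCO2H (3 equiv), Bu4N(O2CPh) (0.2 equiv), toluene, 80 °C
Reagents that add atoms: benzoic acid, OC(=O)c1ccccc1
Why: Carboxylate opening of an epoxide (SN2, inversion at C3); C2 is shielded by quaternary C1, whose silyloxy group sits on the α face the nucleophile must use, and is deactivated by the C1 oxygen, so benzoate should enter at C3 and leave the C2 hydroxyl β and trans to the new ester.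

Step 8
Reactants: 12 (1R,2S,3R)-1-(tert-butyldimethylsilyloxy)-2-hydroxy-1-(hydroxymethyl)cyclohex-5-en-3-yl benzoate; 13 tert-butyl hydroperoxide
Product: 14 (1R,2S,3R,5R,6R)-1-(tert-butyldimethylsilyloxy)-5,6-epoxy-2-hydroxy-1-(hydroxymethyl)cyclohexan-3-yl benzoate (5β,6β-oxirane)
Conditions: VO(acac)2 (5 mol%), tBuOOH (decane), CH2Cl2, 0 °C → rt
Reagents that add atoms: tert-butyl hydroperoxide, CC(C)(C)OO
Why: Hydroxyl-directed vanadium-catalysed epoxidation; the homoallylic C7 hydroxyl and the C2 hydroxyl both lie on the β face and deliver the metal-bound peroxide there, setting C5 and C6 cis to C7.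

Step 9
Reactants: 14 (1R,2S,3R,5R,6R)-1-(tert-butyldimethylsilyloxy)-5,6-epoxy-2-hydroxy-1-(hydroxymethyl)cyclohexan-3-yl benzoate; 15 benzoyl chloride
Product: 16 (1R,2S,3R,5R,6R)-1-(benzoyloxymethyl)-1-(tert-butyldimethylsilyloxy)-5,6-epoxy-2-hydroxycyclohexan-3-yl benzoate
Conditions: BzCl (1.05 equiv), pyridine, CH2Cl2, −20 → 0 °C
Reagents that add atoms: benzoyl chloride, O=C(Cl)c1ccccc1
Why: Selective O-acylation of the primary alcohol; the secondary C2 hydroxyl is flanked by quaternary C1 and the C3 benzoate and should react far more slowly at low temperature.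

Step 10
Reactants: 16 (1R,2S,3R,5R,6R)-1-(benzoyloxymethyl)-1-(tert-butyldimethylsilyloxy)-5,6-epoxy-2-hydroxycyclohexan-3-yl benzoate; 17 acetic anhydride
Product: 18 (1S,2S,3R,5R,6R)-2-acetoxy-1-(benzoyloxymethyl)-1-(tert-butyldimethylsilyloxy)-5,6-epoxycyclohexan-3-yl benzoate
Conditions: Ac2O, DMAP (cat.), pyridine, CH2Cl2, rt
Reagents that add atoms: acetic anhydride, CC(=O)OC(C)=O
Why: DMAP-catalysed acetylation (nucleophilic acyl-transfer catalysis) of the remaining hindered secondary alcohol; oxirane and silyl ether are inert to these conditions.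

Step 11
Reactants: 18 (1S,2S,3R,5R,6R)-2-acetoxy-1-(benzoyloxymethyl)-1-(tert-butyldimethylsilyloxy)-5,6-epoxycyclohexan-3-yl benzoate; 19 diphenyl diselenide
Product: 20 (1S,2S,3R,5S,6S)-2-acetoxy-1-(benzoyloxymethyl)-1-(tert-butyldimethylsilyloxy)-6-hydroxy-5-(phenylselanyl)cyclohexan-3-yl benzoate (5α-SePh, 6β-OH)
Conditions: (PhSe)2, NaBH4, EtOH, 0 °C; then 18, THF/EtOH, rt
Reagents that add atoms: diphenyl diselenide, c1ccc(cc1)[Se][Se]c1ccccc1
Why: Epoxide opening by benzeneselenolate (Sharpless–Lauer conditions, SN2 with inversion at C5); C6 is neopentylic and deactivated by the C1 oxygen, so the soft, weakly basic nucleophile should attack C5 from the α face and leave the C6 hydroxyl β.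

Step 12
Reactants: 20 (1S,2S,3R,5S,6S)-2-acetoxy-1-(benzoyloxymethyl)-1-(tert-butyldimethylsilyloxy)-6-hydroxy-5-(phenylselanyl)cyclohexan-3-yl benzoate
Product: 22 (1S,2S,3R,6R)-2-acetoxy-1-(benzoyloxymethyl)-1-(tert-butyldimethylsilyloxy)-6-hydroxycyclohex-4-en-3-yl benzoate (6β-OH), via selenoxide 21 (not isolated)
Conditions: 30% H2O2, pyridine, THF, 0 °C → rt
Reagents that add atoms: none
Why: Selenoxide syn-elimination; β-hydroxy selenoxides eliminate away from the carbinol carbon, so the cis hydrogen on C4 is lost and the C4=C5 allylic alcohol should form with C6 untouched.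

Step 13
Reactants: 22 (1S,2S,3R,6R)-2-acetoxy-1-(benzoyloxymethyl)-1-(tert-butyldimethylsilyloxy)-6-hydroxycyclohex-4-en-3-yl benzoate
Product: 23 (1S,2S,3R,6R)-2-acetoxy-1-(benzoyloxymethyl)-1,6-dihydroxycyclohex-4-en-3-yl benzoate (1α-OH, 6β-OH, trans diol)
Conditions: HF·pyridine, THF, 0 °C → rt
Reagents that add atoms: none
Why: Fluoride-mediated desilylation under acidic conditions, where acyl migration to the freed hydroxyl groups is slow; no stereocentre is touched.

Step 14
Reactants: 23 (1S,2S,3R,6R)-2-acetoxy-1-(benzoyloxymethyl)-1,6-dihydroxycyclohex-4-en-3-yl benzoate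
Product: 24 (1S,2S,3R,6S)-2-acetoxy-1-(benzoyloxymethyl)-7-oxabicyclo[4.1.0]hept-4-en-3-yl benzoate (target)
Conditions: PPh3, DIAD, THF, 0 °C → rt
Reagents that add atoms: none
Why: Mitsunobu cyclodehydration of a trans-1,2-diol; only the secondary allylic C6 hydroxyl forms the alkoxyphosphonium, the C1 oxygen displaces it from the α face (3-exo-tet, inversion at C6), and no β-hydrogen is placed for elimination.

**Compound list**
1 | benzoic acid | OC(=O)c1ccccc1 | starting material
2 | cyclohexa-2,5-diene-1-carboxylic acid | OC(=O)C1C=CCC=C1 | intermediate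
3 | (trimethylsilyl)diazomethane | C[Si](C)(C)C=[N+]=[N-] | starting material
4 | methyl cyclohexa-2,5-diene-1-carboxylate | COC(=O)C1C=CCC=C1 | intermediate
5 | 2-(phenylsulfonyl)-3-phenyloxaziridine (racemic) | O=S(=O)(N1OC1c1ccccc1)c1ccccc1 | starting material
6 | methyl 1-hydroxycyclohexa-2,5-diene-1-carboxylate | COC(=O)C1(O)C=CCC=C1 | intermediate
7 | tert-butyldimethylsilyl trifluoromethanesulfonate | CC(C)(C)[Si](C)(C)OS(=O)(=O)C(F)(F)F | starting material
8 | methyl 1-(tert-butyldimethylsilyloxy)cyclohexa-2,5-diene-1-carboxylate | COC(=O)C1(O[Si](C)(C)C(C)(C)C)C=CCC=C1 | intermediate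
9 | [1-(tert-butyldimethylsilyloxy)cyclohexa-2,5-dien-1-yl]methanol (achiral) | OCC1(O[Si](C)(C)C(C)(C)C)C=CCC=C1 | intermediate
10 | cumene hydroperoxide | CC(C)(OO)c1ccccc1 | starting material
11 | [(1R,2S,3S)-1-(tert-butyldimethylsilyloxy)-2,3-epoxycyclohex-5-en-1-yl]methanol, oxirane cis to CH2OH | OC[C@]1(O[Si](C)(C)C(C)(C)C)C=CC[C@@H]2O[C@H]12 | intermediate
12 | (1R,2S,3R)-1-(tert-butyldimethylsilyloxy)-2-hydroxy-1-(hydroxymethyl)cyclohex-5-en-3-yl benzoate (2β-OH, 3α-OBz) | O[C@H]1[C@H](OC(=O)c2ccccc2)CC=C[C@]1(CO)O[Si](C)(C)C(C)(C)C | intermediate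
13 | tert-butyl hydroperoxide | CC(C)(C)OO | starting material
14 | (1R,2S,3R,5R,6R)-1-(tert-butyldimethylsilyloxy)-5,6-epoxy-2-hydroxy-1-(hydroxymethyl)cyclohexan-3-yl benzoate (oxirane β) | O[C@H]1[C@H](OC(=O)c2ccccc2)C[C@H]2O[C@H]2[C@]1(CO)O[Si](C)(C)C(C)(C)C | intermediate
15 | benzoyl chloride | O=C(Cl)c1ccccc1 | starting material
16 | (1R,2S,3R,5R,6R)-1-(benzoyloxymethyl)-1-(tert-butyldimethylsilyloxy)-5,6-epoxy-2-hydroxycyclohexan-3-yl benzoate | O[C@H]1[C@H](OC(=O)c2ccccc2)C[C@H]2O[C@H]2[C@]1(COC(=O)c1ccccc1)O[Si](C)(C)C(C)(C)C | intermediate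
17 | acetic anhydride | CC(=O)OC(C)=O | starting material
18 | (1S,2S,3R,5R,6R)-2-acetoxy-1-(benzoyloxymethyl)-1-(tert-butyldimethylsilyloxy)-5,6-epoxycyclohexan-3-yl benzoate | CC(=O)O[C@H]1[C@H](OC(=O)c2ccccc2)C[C@H]2O[C@H]2[C@]1(COC(=O)c1ccccc1)O[Si](C)(C)C(C)(C)C | intermediate
19 | diphenyl diselenide | c1ccc(cc1)[Se][Se]c1ccccc1 | starting material
20 | (1S,2S,3R,5S,6S)-2-acetoxy-1-(benzoyloxymethyl)-1-(tert-butyldimethylsilyloxy)-6-hydroxy-5-(phenylselanyl)cyclohexan-3-yl benzoate (5α-SePh, 6β-OH) | CC(=O)O[C@H]1[C@H](OC(=O)c2ccccc2)C[C@H]([Se]c2ccccc2)[C@@H](O)[C@]1(COC(=O)c1ccccc1)O[Si](C)(C)C(C)(C)C | intermediate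
21 | selenoxide of 20 (C5 phenylseleninyl, configuration at selenium undefined) | CC(=O)O[C@H]1[C@H](OC(=O)c2ccccc2)C[C@H]([Se](=O)c2ccccc2)[C@@H](O)[C@]1(COC(=O)c1ccccc1)O[Si](C)(C)C(C)(C)C | intermediate
22 | (1S,2S,3R,6R)-2-acetoxy-1-(benzoyloxymethyl)-1-(tert-butyldimethylsilyloxy)-6-hydroxycyclohex-4-en-3-yl benzoate (6β-OH) | CC(=O)O[C@H]1[C@H](OC(=O)c2ccccc2)C=C[C@@H](O)[C@]1(COC(=O)c1ccccc1)O[Si](C)(C)C(C)(C)C | intermediate
23 | (1S,2S,3R,6R)-2-acetoxy-1-(benzoyloxymethyl)-1,6-dihydroxycyclohex-4-en-3-yl benzoate (1α-OH, 6β-OH) | CC(=O)O[C@H]1[C@H](OC(=O)c2ccccc2)C=C[C@@H](O)[C@]1(COC(=O)c1ccccc1)O | intermediate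
24 | (1S,2S,3R,6S)-2-acetoxy-1-(benzoyloxymethyl)-7-oxabicyclo[4.1.0]hept-4-en-3-yl benzoate (EANPDB:ANNO_02019) | CC(=O)O[C@H]1[C@H](OC(=O)c2ccccc2)C=C[C@@H]2O[C@@]21COC(=O)c1ccccc1 | target

Total step count: 14. Longest linear sequence: 14 steps (benzoic acid 1 to target 24).

**Steps most likely to fail**

Step 6. The catalyst may discriminate poorly between the two enantiotopic alkenes, or oxygen transfer may stall next to the silyloxy-bearing quaternary carbon while over-oxidation to the meso bis-epoxide continues. The fallback is a resolution and sets out from 9. Achiral VO(acac)2/tBuOOH, with the same syn direction by C7–OH, gives 11 together with its mirror image, ent-11 F1. The racemate is esterified at C7–OH with (S)-2-methoxy-2-phenylacetic acid (DCC, DMAP) to two diastereomers, the (S)-O-methylmandelate of 11 F2 and the (S)-O-methylmandelate of ent-11 F3, which are separated by chromatography or crystallisation. iBu2AlH at −78 °C cleaves F2 and the sequence comes back to the route at 11.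

Step 11. The basic selenolate and the C6 alkoxide it generates may transfer or cleave ester groups or let the silyl group migrate. The opening may also be slow, because the conformer that offers C5 for diaxial attack carries its substituents axially. The fallback sets out from 18 and uses no alkoxide. Me3SiOTf/2,6-lutidine in toluene (−78 °C → rt), then DBU, isomerises the oxirane by anti elimination of the C4 hydrogen to the allylic silyl ether, the C6 O-trimethylsilyl ether of 22 F4, with the oxygen capped as it forms. Citric acid in MeOH then frees the C6 hydroxyl and the sequence comes back to the route at 22, replacing steps 11 and 12.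

Step 14. The diol may be eroded by acyl migration before it reaches the phosphonium stage, or the allylic alkoxyphosphonium may be intercepted (SN2' or external nucleophile) instead of closing. The fallback sets out from 22, before desilylation. MsCl/Et3N in CH2Cl2 at −20 °C gives the C6 methanesulfonate of 22 F5. Bu4NF in THF at 0 °C then removes the silyl group, and the C1 alkoxide should close at once on C6 with inversion, so the sequence comes back to the route at target 24 and replaces steps 13 and 14.

**Further compounds**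
F1 | step 6 | ent-11, [(1S,2R,3R)-1-(tert-butyldimethylsilyloxy)-2,3-epoxycyclohex-5-en-1-yl]methanol | OC[C@@]1(O[Si](C)(C)C(C)(C)C)C=CC[C@H]2O[C@@H]12
F2 | step 6 | (S)-2-methoxy-2-phenylacetate (C7 ester) of 11 | CO[C@H](C(=O)OC[C@]1(O[Si](C)(C)C(C)(C)C)C=CC[C@@H]2O[C@H]12)c1ccccc1
F3 | step 6 | (S)-2-methoxy-2-phenylacetate (C7 ester) of ent-11 | CO[C@H](C(=O)OC[C@@]1(O[Si](C)(C)C(C)(C)C)C=CC[C@H]2O[C@@H]12)c1ccccc1
F4 | step 11 | C6 O-trimethylsilyl ether of 22 | CC(=O)O[C@H]1[C@H](OC(=O)c2ccccc2)C=C[C@@H](O[Si](C)(C)C)[C@]1(COC(=O)c1ccccc1)O[Si](C)(C)C(C)(C)C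
F5 | step 14 | C6 methanesulfonate of 22 | CC(=O)O[C@H]1[C@H](OC(=O)c2ccccc2)C=C[C@@H](OS(C)(=O)=O)[C@]1(COC(=O)c1ccccc1)O[Si](C)(C)C(C)(C)C
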